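## Retrosynthetic overview

1. 25 ⇒ 24 (a Schenck ene reaction puts O2 on C11 and moves the alkene to C9=C10) ⇒ 21 (ester on O1, C2 carbinol to ketone). Only functional-group changes follow the key step.
2. 21 ⇒ 15 + 6. One flask delivers the C7–C8 bond, the whole C8–C13 chain, the 7,14-oxirane and the C7 stereocentre: a Shapiro vinyllithium (C7) adds to 4,4-dimethylcyclobutenone (C8 is its carbonyl carbon), the ring opens with strain release (4π), and t-BuOOH finishes the sequence.
3. Enabling feature: the ketone carbon C8 and the oxygen-bearing gem-dimethyl carbon C11 stand 1,4 across C9=C10, so C8–C9–C10–C11 is the opened form of a cyclobutene ring with a temporary C8–C11 bond. C7 is both an oxirane carbon and the α-carbon of the C8 ketone, which is the retron of an α-methylene ketone, so C7 can be an sp2 carbanion.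
4. 15 ⇒ (R)-carvone 7, which supplies the six-membered ring, C15, the C6 configuration, C7 and C14. O1 comes from enolate hydroxylation anti to the isopropenyl group, the 3,4-oxirane from C2–OH-directed epoxidation, and the hydrazone from isopropenyl via acetyl.
5. Ring order: cyclohexane (from 7), then the 3,4-oxirane (step 6), then the 7,14-oxirane (step 9). The auxiliary cyclobutene is made in step 1 and opened in step 9.

Key step: step 9

Remark on numbering (bisabolane): ring C1–C6, where C1 bears the ester oxygen, C2 is the ring ketone, C3/C4 are the ring oxirane, C5 is CH2 and C6 carries the side chain. C7 is the quaternary oxirane carbon, C8 the side-chain ketone, C9=C10 the alkene, C11 the hydroperoxy carbon, C12/C13 its methyls, C14 the oxirane CH2, and C15 the methyl on C3.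

## Route

Step 1
Reactants: 1 isobutyryl chloride; 2 ethoxyacetylene
Product: 4 3-ethoxy-4,4-dimethylcyclobut-2-en-1-one, via dimethylketene 3 (not isolated)
Conditions: Et3N, Et2O, 0 °C to rt
Reagents that add atoms: none
Why: Dehydrochlorination gives dimethylketene, which is trapped in a regioselective thermal [2+2] ketene–ynol ether cycloaddition (nucleophilic alkyne CH to the ketene carbonyl carbon), the standard entry to 3-alkoxycyclobutenones, and no stereocentre is formed.

Step 2
Reactants: 4 3-ethoxy-4,4-dimethylcyclobut-2-en-1-one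
Product: 6 4,4-dimethylcyclobut-2-en-1-one, via ethoxycyclobutenol 5 (not isolated)
Conditions: i-Bu2AlH, Et2O, −78 °C; then 1 M HCl, 0 °C; 6 kept as a dried THF solution
Reagents that add atoms: water, O
Why: 1,2-Reduction of the vinylogous ester, then acid-induced ionisation and hydrolysis of the 3-ethoxy allylic alcohol (Stork–Danheiser-type carbonyl transposition), should give the parent, non-enolisable cyclobutenone, and no stereocentre survives.

Step 3
Reactants: 7 (R)-(−)-carvone
Product: 9 (5S,6S)-6-hydroxy-2-methyl-5-(prop-1-en-2-yl)cyclohex-2-en-1-one, via sodium dienolate 8 (not isolated)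
Conditions: NaN(SiMe3)2, THF, −78 °C; 2-(phenylsulfonyl)-3-phenyloxaziridine, −78 °C; AcOH
Reagents that add atoms: 2-(phenylsulfonyl)-3-phenyloxaziridine, O=S(=O)(N1OC1c1ccccc1)c1ccccc1
Why: Kinetic α'-deprotonation gives the cross-conjugated dienolate, and the Davis oxaziridine hydroxylation should occur on the face anti to the neighbouring isopropenyl group, which sets O1 trans to the C6 substituent.

Step 4
Reactants: 9 (5S,6S)-6-hydroxycarvone
Product: 10 (5S,6S)-2-methyl-5-(prop-1-en-2-yl)-6-(triisopropylsilyloxy)cyclohex-2-en-1-one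
Conditions: TIPSOTf, 2,6-lutidine, CH2Cl2, 0 °C
Reagents that add atoms: triisopropylsilyl triflate, CC(C)[Si](OS(=O)(=O)C(F)(F)F)(C(C)C)C(C)C
Why: Standard silylation of the ketol with a silyl triflate touches no stereocentre and gives a TIPS ether that tolerates the organolithium, peroxide and periodinane steps and enlarges the C1 flank of C6.

Step 5
Reactants: 10 TIPS ether of 6-hydroxycarvone
Product: 11 (1S,5S,6S)-2-methyl-5-(prop-1-en-2-yl)-6-(triisopropylsilyloxy)cyclohex-2-en-1-ol
Conditions: NaBH4, CeCl3·7H2O, MeOH, −78 to 0 °C
Reagents that add atoms: none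
Why: Luche 1,2-reduction with axial hydride delivery should give the pseudo-equatorial C2 alcohol, cis to the isopropenyl group and trans to OTIPS, as in the reduction of carvone to cis-carveol.

Step 6
Reactants: 11 allylic alcohol
Product: 12 (1R,2R,3S,4S,6S)-1-methyl-4-(prop-1-en-2-yl)-3-(triisopropylsilyloxy)-7-oxabicyclo[4.1.0]heptan-2-ol
Conditions: VO(acac)2 (cat.), t-BuOOH (decane), CH2Cl2, 0 °C to rt
Reagents that add atoms: tert-butyl hydroperoxide, CC(C)(C)OO
Why: Vanadium-catalysed hydroxyl-directed epoxidation delivers oxygen syn to the C2–OH and so sets C3 and C4 with the oxirane cis to the side chain (the face that alkaline peroxide on the enone would not give), while the undirected isopropenyl group is left alone.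

Step 7
Reactants: 12 epoxy alcohol
Product: 14 (1R,2R,3S,4R,6S)-4-acetyl-1-methyl-3-(triisopropylsilyloxy)-7-oxabicyclo[4.1.0]heptan-2-ol, via secondary ozonide 13 (not isolated)
Conditions: O3, CH2Cl2, −78 °C; Me2S, −78 °C to rt
Reagents that add atoms: ozone, [O-][O+]=O
Why: Ozonolysis with reductive work-up cleaves the only remaining C=C bond and turns C7 into a methyl ketone whose CH3 is the future C14, and these neutral conditions should leave C6 unepimerised.

Step 8
Reactants: 14 methyl ketone
Product: 15 (E)-2,4,6-triisopropylbenzenesulfonylhydrazone of 14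
Conditions: 2,4,6-triisopropylbenzenesulfonyl hydrazide, THF, rt
Reagents that add atoms: 2,4,6-triisopropylbenzenesulfonyl hydrazide, CC(C)c1cc(C(C)C)c(S(=O)(=O)NN)c(C(C)C)c1
Why: Condensation of the methyl ketone with the sulfonyl hydrazide should give, for steric reasons, the (E)-hydrazone, whose N-sulfonyl group lies syn to the CH3 and directs the later deprotonation to that carbon.

Step 9
Reactants: 15 trisylhydrazone; 6 4,4-dimethylcyclobut-2-en-1-one
Product: 21 (1S,2R,3R,4S,6R,7R)-3,4:7,14-diepoxy-2-hydroxy-1-(triisopropylsilyloxy)bisabol-10-en-8-one, via vinyllithium 16 (not isolated), via lithium cyclobutenolate 17 (not isolated), via lithium dienolate 18 (not isolated), via skipped dienone 19 (not isolated), via peroxy enolate 20 (not isolated)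
Conditions: n-BuLi (3.1 equiv), THF, −78 to 0 °C; 6 (1.3 equiv), −78 to 0 °C; t-BuOOH (decane, 6 equiv), −78 to 0 °C; AcOH
Reagents that add atoms: tert-butyl hydroperoxide, CC(C)(C)OO
Why: Proposed new method: n-BuLi removes the O–H, N–H and syn-CH3 protons of 15, Shapiro fragmentation (loss of sulfinate and N2) gives vinyllithium 16, which should add 1,2 to the strained, non-enolisable ketone 6; cyclobutenolate 17 then opens by an alkoxide-accelerated conrotatory 4π electrocyclic reaction that cleaves the C8–C11 σ-bond (oxido group turning outward, ring strain released) to dienolate 18, and t-BuOOH acts twice, first as the acid that protonates 18 kinetically at C9 to the skipped dienone 19 and then, as t-BuOOLi, as the nucleophilic oxidant that adds to C14 to give peroxy enolate 20. The closest known reaction types are the trapping of Shapiro vinyllithiums with ketones, the low-temperature anionic ring opening of the cyclobutenolates formed from alkenyllithiums with squarate esters or benzocyclobutenones, and the Weitz–Scheffer epoxidation of enones with t-BuOOLi in THF; what is new is their union, in which a cyclobutenone serves as a β,γ-unsaturated acyl cation equivalent toward a vinyl anion. One ring is opened (cyclobutene, 4π conrotatory) and one is closed: the 7,14-oxirane forms by 3-exo-tet attack of the enolate carbon C7 on the proximal peroxide oxygen with loss of tert-butoxide. The only new stereocentre, C7, is set in this closure: A(1,3) strain holds the C6–H bond in the enolate plane, the two faces of C7 are then flanked by C5H2 and by C1–OTIPS, and oxygen should enter from the C5 side, which corresponds to 7R. The step needs 1,2- over 1,4-addition (hard lithium reagent, β-carbon next to the quaternary carbon), 4π opening without subsequent 6π closure of the cross-conjugated trienolate (the gem-dimethyl terminus would have to turn one methyl inward, so closure should need much higher temperature), α- over γ-protonation (cold quench, medium buffered by excess t-BuOOH) and oxidation of the enone only (t-BuOOLi does not attack the electron-rich C10=C11 bond). The TIPS group is chosen because it resists O-to-O and O-to-C silyl shifts in the lithiated intermediates, and the C2 alkoxide, syn to the 3,4-oxirane oxygen, cannot undergo Payne rearrangement.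

Step 10
Reactants: 21 epoxy alcohol
Product: 22 (1S,3S,4S,6R,7R)-3,4:7,14-diepoxy-1-(triisopropylsilyloxy)bisabol-10-ene-2,8-dione
Conditions: Dess–Martin periodinane, NaHCO3, CH2Cl2, 0 °C to rt
Reagents that add atoms: none
Why: Buffered Dess–Martin oxidation converts the C2 carbinol, which has served its purpose as directing group, into the ring ketone under non-enolising conditions that should neither move the skipped C10=C11 bond nor epimerise C1.

Step 11
Reactants: 22 silyloxy dione
Product: 23 (1S,3S,4S,6R,7R)-3,4:7,14-diepoxy-1-hydroxybisabol-10-ene-2,8-dione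
Conditions: HF·pyridine, THF/pyridine, 0 °C to rt
Reagents that add atoms: none
Why: Fluoride-driven Si–O cleavage should be tolerated because both oxiranes are now α-keto oxiranes and thus deactivated toward acid opening, and because the weakly acidic medium avoids enolisation at C1 and C9.

Step 12
Reactants: 23 ketol
Product: 24 (1S,3S,4S,6R,7R)-3,4:7,14-diepoxy-1-(3-methylbutanoyloxy)bisabol-10-ene-2,8-dione
Conditions: isovaleryl chloride, pyridine, DMAP (cat.), CH2Cl2, 0 °C
Reagents that add atoms: isovaleryl chloride, CC(C)CC(Cl)=O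
Why: DMAP-catalysed acylation of the secondary ketol proceeds with retention at C1, whose equatorial ester trans to the C6 substituent is also the thermodynamically preferred arrangement.

Step 13
Reactants: 24 prenyl ketone
Product: 25 (1S,3S,4S,6R,7R,9E)-3,4:7,14-diepoxy-11-hydroperoxy-1-(3-methylbutanoyloxy)bisabol-9-ene-2,8-dione (CNP0131119.1)
Conditions: O2, tetraphenylporphyrin (cat.), visible light, CH2Cl2, −20 °C
Reagents that add atoms: dioxygen, O=O
Why: In the Schenck ene reaction singlet oxygen attacks the only electron-rich alkene, abstraction of a C9 hydrogen should be favoured because the developing C9=C10 bond becomes conjugated with the C8 ketone, oxygen ends on C11, and the E alkene results from the transition state that keeps the acyl group away from the gem-dimethyl carbon, with no stereocentre formed.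

## Compound list

1 | isobutyryl chloride | CC(C)C(Cl)=O | starting material
2 | ethoxyacetylene | CCOC#C | starting material
3 | dimethylketene | CC(C)=C=O | intermediate
4 | 3-ethoxy-4,4-dimethylcyclobut-2-en-1-one | CCOC1=CC(=O)C1(C)C | intermediate
5 | 3-ethoxy-4,4-dimethylcyclobut-2-en-1-ol (racemic) | CCOC1=CC(O)C1(C)C | intermediate
6 | 4,4-dimethylcyclobut-2-en-1-one | CC1(C)C=CC1=O | intermediate
7 | (R)-(−)-carvone | CC1=CC[C@H](CC1=O)C(C)=C | starting material
8 | sodium cross-conjugated dienolate of carvone | C1=C(O[Na])C(C)=CC[C@H]1C(C)=C | intermediate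
9 | (5S,6S)-6-hydroxycarvone (OH trans to isopropenyl) | O[C@@H]1C(=O)C(C)=CC[C@H]1C(C)=C | intermediate
10 | (5S,6S)-6-(triisopropylsilyloxy)carvone | CC(C)[Si](C(C)C)(C(C)C)O[C@@H]1C(=O)C(C)=CC[C@H]1C(C)=C | intermediate
11 | (1S,5S,6S)-2-methyl-5-(prop-1-en-2-yl)-6-(triisopropylsilyloxy)cyclohex-2-en-1-ol (OH cis to isopropenyl, trans to OTIPS) | CC(C)[Si](C(C)C)(C(C)C)O[C@@H]1[C@@H](O)C(C)=CC[C@H]1C(C)=C | intermediate
12 | (1R,2R,3S,4S,6S)-1-methyl-4-(prop-1-en-2-yl)-3-(triisopropylsilyloxy)-7-oxabicyclo[4.1.0]heptan-2-ol (oxirane syn to OH and to isopropenyl) | CC(C)[Si](C(C)C)(C(C)C)O[C@@H]1[C@@H](O)[C@@]2(C)O[C@H]2C[C@H]1C(C)=C | intermediate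
13 | secondary ozonide of 12 (1,2,4-trioxolane at the former isopropenyl group, epimers at the trioxolane carbon) | CC(C)[Si](C(C)C)(C(C)C)O[C@@H]1[C@@H](O)[C@@]2(C)O[C@H]2C[C@H]1C3(C)OCOO3 | intermediate
14 | (1R,2R,3S,4R,6S)-4-acetyl-1-methyl-3-(triisopropylsilyloxy)-7-oxabicyclo[4.1.0]heptan-2-ol | CC(C)[Si](C(C)C)(C(C)C)O[C@@H]1[C@@H](O)[C@@]2(C)O[C@H]2C[C@H]1C(C)=O | intermediate
15 | (E)-2,4,6-triisopropylbenzenesulfonylhydrazone of 14 | CC(C)[Si](C(C)C)(C(C)C)O[C@@H]1[C@@H](O)[C@@]2(C)O[C@H]2C[C@H]1/C(C)=N/NS(=O)(=O)c3c(C(C)C)cc(C(C)C)cc3C(C)C | intermediate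
16 | C7 vinyllithium, C2 lithium alkoxide | CC(C)[Si](C(C)C)(C(C)C)O[C@@H]1[C@@H](O[Li])[C@@]2(C)O[C@H]2C[C@H]1C([Li])=C | intermediate
17 | lithium 1-alkenyl-4,4-dimethylcyclobut-2-en-1-olate (C8 epimers) | CC(C)[Si](C(C)C)(C(C)C)O[C@@H]1[C@@H](O[Li])[C@@]2(C)O[C@H]2C[C@H]1C(=C)C3(O[Li])C=CC3(C)C | intermediate
18 | lithium dienolate (oxido group outward, C7 cis to C10 across C8=C9) | CC(C)[Si](C(C)C)(C(C)C)O[C@@H]1[C@@H](O[Li])[C@@]2(C)O[C@H]2C[C@H]1C(=C)/C(O[Li])=C\C=C(C)C | intermediate
19 | skipped dienone (7(14),10-dien-8-one) | CC(C)[Si](C(C)C)(C(C)C)O[C@@H]1[C@@H](O)[C@@]2(C)O[C@H]2C[C@H]1C(=C)C(=O)CC=C(C)C | intermediate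
20 | lithium enolate bearing the C14 tert-butylperoxy group | CC(C)[Si](C(C)C)(C(C)C)O[C@@H]1[C@@H](O)[C@@]2(C)O[C@H]2C[C@H]1C(COOC(C)(C)C)=C(O[Li])CC=C(C)C | intermediate
21 | (1S,2R,3R,4S,6R,7R)-3,4:7,14-diepoxy-2-hydroxy-1-(triisopropylsilyloxy)bisabol-10-en-8-one | CC(C)[Si](C(C)C)(C(C)C)O[C@@H]1[C@@H](O)[C@@]2(C)O[C@H]2C[C@H]1[C@]1(C(=O)CC=C(C)C)CO1 | intermediate
22 | (1S,3S,4S,6R,7R)-3,4:7,14-diepoxy-1-(triisopropylsilyloxy)bisabol-10-ene-2,8-dione | CC(C)[Si](C(C)C)(C(C)C)O[C@@H]1C(=O)[C@@]2(C)O[C@H]2C[C@H]1[C@]1(C(=O)CC=C(C)C)CO1 | intermediate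
23 | (1S,3S,4S,6R,7R)-3,4:7,14-diepoxy-1-hydroxybisabol-10-ene-2,8-dione | O[C@@H]1C(=O)[C@@]2(C)O[C@H]2C[C@H]1[C@]1(C(=O)CC=C(C)C)CO1 | intermediate
24 | (1S,3S,4S,6R,7R)-3,4:7,14-diepoxy-1-(3-methylbutanoyloxy)bisabol-10-ene-2,8-dione | CC(C)CC(=O)O[C@@H]1C(=O)[C@@]2(C)O[C@H]2C[C@H]1[C@]1(C(=O)CC=C(C)C)CO1 | intermediate
25 | (1S,3S,4S,6R,7R,9E)-3,4:7,14-diepoxy-11-hydroperoxy-1-(3-methylbutanoyloxy)bisabol-9-ene-2,8-dione (CNP0131119.1) | CC(C)CC(=O)O[C@@H]1C(=O)[C@@]2(C)O[C@H]2C[C@H]1[C@]1(C(=O)/C=C/C(C)(C)OO)CO1 | target

## Step count and risks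

Total step count: 13. Longest linear sequence: 11 steps (steps 3–13, from (R)-carvone).

Steps most likely to fail:

**Step 9.**
- What may go wrong: conjugate instead of carbonyl addition to the cyclobutenone; ring opening that becomes fast only at temperatures where silyl shifts or electrocyclic closure of the trienolate set in; interference of the sulfinate or drift of the skipped alkene into conjugation during the one-pot peroxide finish; insufficient facial selectivity in the oxirane closure.
- Fallback (known chemistry only), from 15 to 22: vinyllithium 16 is generated in the same way and added to the acyclic aldehyde 4-methylpent-3-enal F1, made by Dess–Martin oxidation of commercial 4-methylpent-3-en-1-ol. This gives the C8 allylic alcohol F2 as an inconsequential epimer mixture. Dess–Martin oxidation of both carbinols of F2 gives the 7(14),10-diene-2,8-dione F3. A separate Weitz–Scheffer epoxidation (t-BuOOH, DBU, toluene, 0 °C) closes the 7,14-oxirane under the same A(1,3) control and rejoins the route at 22.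

**Step 13.**
- What may go wrong: poor regioselectivity of the ene reaction (hydrogen abstraction from the methyl group cis to the chain instead of from C9), or loss of the hydroperoxide during isolation.
- Fallback, from 24 to 25: the oxygen is brought in as ground-state O2 through the weak, doubly activated C9–H bond instead of through the alkene. This is a radical-chain autoxidation (O2, N-hydroxyphthalimide (cat.), di-tert-butyl hyponitrite (cat.), MeCN, 35 °C), the reaction type by which β,γ-unsaturated ketones such as 5-en-3-one steroids give γ-hydroperoxy enones. The delocalised C9/C11 radical should be trapped at the tertiary C11 with the enone conjugation retained. This fallback makes no new compound (F0).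

**Step 3.**
- What may go wrong: proton exchange between product alkoxide and dienolate, attack of the dienolate on the sulfonimine by-product, and incomplete anti selectivity.
- Fallback, from 7 to 10: carvone is converted by soft enolisation (TIPSOTf, Et3N, CH2Cl2, 0 °C) into the cross-conjugated silyl dienol ether F4. A Rubottom oxidation (m-CPBA, NaHCO3, CH2Cl2, −20 °C) attacks the electron-rich enol ether bond anti to the isopropenyl group and, after 1,4-silyl migration, gives 10 directly, so that 9 is bypassed.

## Further compounds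

F1 | step 9 | 4-methylpent-3-enal | CC(C)=CCC=O
F2 | step 9 | C8 allylic alcohol (C8 epimers), 3,4-epoxy-2,8-dihydroxy-1-(triisopropylsilyloxy)bisabola-7(14),10-diene | CC(C)[Si](C(C)C)(C(C)C)O[C@@H]1[C@@H](O)[C@@]2(C)O[C@H]2C[C@H]1C(=C)C(O)CC=C(C)C
F3 | step 9 | 3,4-epoxy-1-(triisopropylsilyloxy)bisabola-7(14),10-diene-2,8-dione | CC(C)[Si](C(C)C)(C(C)C)O[C@@H]1C(=O)[C@@]2(C)O[C@H]2C[C@H]1C(=C)C(=O)CC=C(C)C
F0 | step 13 | none | none
F4 | step 3 | cross-conjugated triisopropylsilyl dienol ether of (R)-carvone | C1=C(O[Si](C(C)C)(C(C)C)C(C)C)C(C)=CC[C@H]1C(C)=C
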